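Readings and results stem from a simulated flask from invented constants; scatter was added.

The right-handed substrate is the slow hand. In the midnight run at 6.00 h, its product reads 13.8 % against 26.6 % for the left-handed product. Can the racemization catalyst in the flask below turn slow right-handed substrate into left-handed while the free catalyst works?

| flask | left-handed substrate | right-handed substrate | partner | free catalyst | racemization catalyst | remark | time |
|---|---|---|---|---|---|---|---|
| midnight | 0.14 M | 0.14 M | 4 equiv (fed, over 2.0 h) | 0.2 mol% | 5 mol% | run made earlier; the fed solution adds 0.20 times the starting volume |  |
| summer | 0.58 M | 0.58 M | 4 equiv (fed, over 2.0 h) | 0.2 mol% | 5 mol% | run made earlier; the fed solution adds 0.20 times the starting volume |  |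
| autumn | 0.29 M | 0.29 M | 4 equiv (fed, over 2.0 h) | 0.2 mol% | 10 mol% | run made earlier; the fed solution adds 0.20 times the starting volume |  |
| flask | 0.29 M | 0.29 M | 4.00 equiv (fed, over 2.0 h) | 0.2 mol% | 5 mol% | the fed solution adds 0.20 times the starting volume | 5.0 h |

| run | time / h | left-handed product / % | right-handed product / % |
|---|---|---|---|
| midnight | 0.833 | 2.1 | 0.2 |
| midnight | 2.00 | 8.0 | 4.3 |
| midnight | 4.00 | 18.2 | 11.4 |
| midnight | 6.00 | 26.6 | 13.8 |
| summer | 0.833 | 18.8 | 9.4 |
| summer | 2.00 | 46.4 | 28.5 |
| summer | 4.00 | 52.8 | 43.5 |
| summer | 6.00 | 51.9 | 46.7 |
| autumn | 1.50 | 17.7 | 7.1 |
| autumn | 3.00 | 34.5 | 20.7 |
| autumn | 5.00 | 45.2 | 28.3 |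
| autumn | 6.00 | 46.7 | 34.0 |

(each reading ± 1 percentage point)

- free catalyst is single-handed; left-handed substrate and right-handed substrate are mirror images of each other, charged as a racemate, each of them at the stated concentration
- charges are per starting volume, the dose included; the dosed solution carries all of it
- candidate steps: partner + free catalyst + left-handed substrate -> free catalyst + left-handed product; partner + free catalyst + right-handed substrate -> free catalyst + right-handed product; left-handed substrate + racemization catalyst <-> right-handed substrate + racemization catalyst; racemization catalyst -> spent catalyst A; partner + racemization catalyst -> spent catalyst B; 2 racemization catalyst -> spent catalyst C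
- an excess is below zero if the other one leads

- left-handed product and right-handed product together, in percent of the left-handed substrate and right-handed substrate charged together, at 5.0 h
- excess of left-handed product over right-handed product in the product at 5.0 h
- whether the exchange between left-handed substrate and right-handed substrate keeps pace with the reaction: how far the product's excess at 5.0 h gets from its value without exchange to its value with instant exchange (above 80 % keeps pace, below 20 % hardly takes part, else lags behind)

Both product steps carry the same partner and free catalyst. So dividing one rate by the other cancels them, and the feed and the clock with them. Without exchange this integrates in closed form: the left-handed fraction remaining equals the right-handed fraction remaining raised to a power s. Each substrate is half of the charge, so each fraction remaining is one less twice its product reading. Taken as free of exchange, the midnight run at 6.00 h reads s = 2.35. This selectivity factor carries the scatter of its readings.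

Two chemists dispute the flask. The second says exchange is instant, so the two substrates stay equal. The excess then holds at s less one over s plus one, 40.3 %. The autumn run at 1.50 h reads 42.7 %.

The first says exchange hardly counts. Low conversion suits both views, since the power rule tends to that excess too. But autumn, with twice the racemization catalyst of the flask, falls to 23.0 % at 5.00 h.

For the flask, the reckoning here borrows the right-handed fraction from the autumn run at that time, 43.4 %. The power rule makes the left-handed fraction 14.1 %. That gives a yield of 71.3 % and an excess of 20.6 %.

The forecast sides with the first chemist on its own grounds: yield 72 %, excess 21 %, exchange hardly takes part. Its yield stands 0.70 percentage points above the reckoning here. In its words, “Halving the racemization catalyst should therefore change little.”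

The flask gives 74.9 % and 20.3 %. The exchange hardly takes part, getting 10 % of the way.

    partner + free catalyst + left-handed substrate → free catalyst + left-handed product (k = 25.0 /M²/min)
    partner + free catalyst + right-handed substrate → free catalyst + right-handed product (k = 11.0 /M²/min)
    left-handed substrate + racemization catalyst ⇌ right-handed substrate + racemization catalyst, rate k3*[racemization catalyst]*[left-handed substrate] forward; the back reaction follows from the equilibrium constant (k = 1.80 /M/min)
    racemization catalyst → spent catalyst A (k = 0.0200 /min)
    partner + racemization catalyst → spent catalyst B (k = 0.0220 /M/min)
    2 racemization catalyst → spent catalyst C (k = 0.640 /M/min)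

The second chemist keeps low conversion, as in the autumn run at 1.50 h, where both views give the same excess. In the flask, 38 % of the right-handed charge remains at 5.00 h, so the power rule gives 10.3 % of the left-handed charge, and the flask holds 12 %. The neighbouring flask takes 1.60 equiv of partner. There 70 % of the right-handed charge remains. The rule gives 43.1 % of the left-handed charge and an excess of 31.0 %. That neighbouring flask holds 47 % of the left-handed charge, at a yield of 41.6 % and an excess of 31.3 %.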